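**Plan**
1. The retrosynthesis first removes the three O-methyl groups. It then cuts the C1′–C6′ bond of both 2,4-dihydroxyphenyl rings (rings D and E), so each aroyl group unfolds into an open seven-carbon chain.
2. Enabling feature: in rings D and E the ketone sits on C1′, oxygen sits on C2′ and C4′, and C6′ is a plain CH. This is the pattern of a 1,3,5-trioxo chain whose last carbon is at the aldehyde level, carried here as a β-methoxyvinyl ketone.
3. Further cuts: the carbonyl-C–C1′ bonds (naphthalene-2,3-dicarbaldehyde plus a diketone dianion), C2′–C3′ of the chain reagent (enolate acylation), C1–C2 and C3–C4 of naphthalene ring B (Diels–Alder), and C1–C8a (Friedel–Crafts).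
4. Forward: rings A (dimethoxybenzo) and C (anisyl) are bought, and ring B arises by photoenolisation, cycloaddition and dehydration. The two chains are then joined to C2 and C3, rings D and E close together in one flask, and the methyl ethers are cleaved last.
5. The target has no stereocentre and no stereogenic double bond. The carbinol centres formed on the way are made without control and are erased by dehydration or oxidation.

Key step: step 8

Remark: β-di- and triketones are drawn and named as keto forms although they exist largely as chelated enols; the connectivity is unaffected.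

**Step 1**
Reactants: 1 3,4-dimethoxytoluene; 2 4-methoxybenzoyl chloride
Product: 3 (4,5-dimethoxy-2-methylphenyl)(4-methoxyphenyl)methanone
Conditions: AlCl3 (1.2 equiv), CH2Cl2, 0 → 23 °C; ice/1 M HCl
Reagents that add atoms: none
Why: Friedel–Crafts acylation; C6 of 1 (para to the 3-methoxy group, ortho to the methyl group) is the most activated and least hindered site, so the ketone lands next to the methyl group as the photoenolisation requires.

**Step 2**
Reactants: 3 (4,5-dimethoxy-2-methylphenyl)(4-methoxyphenyl)methanone; 4 dimethyl acetylenedicarboxylate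
Product: 7 dimethyl 6,7-dimethoxy-1-(4-methoxyphenyl)naphthalene-2,3-dicarboxylate, via (E)-photoenol 5 (not isolated), via racemic hydroxydihydronaphthalene cycloadduct 6 (not isolated)
Conditions: hν (365 nm), 4 (3 equiv), degassed toluene, 23 °C; then p-TsOH·H2O (10 mol %), 110 °C
Reagents that add atoms: none
Why: Photoenolisation/Diels–Alder sequence, in which 1,5-hydrogen transfer in the excited o-methylbenzophenone gives the long-lived (E)-hydroxy-o-quinodimethane, the acetylenic dienophile traps it, and acid removes water from the doubly benzylic carbinol to aromatise ring B, erasing the racemic carbinol centre of 6.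

**Step 3**
Reactants: 7 dimethyl 6,7-dimethoxy-1-(4-methoxyphenyl)naphthalene-2,3-dicarboxylate
Product: 8 [6,7-dimethoxy-1-(4-methoxyphenyl)naphthalene-2,3-diyl]dimethanol
Conditions: LiAlH4 (3 equiv), THF, 0 → 66 °C; quench with Na2SO4·10H2O
Reagents that add atoms: none
Why: Hydride reduction of both aryl esters with LiAlH4, a routine operation on 1-arylnaphthalene-2,3-dicarboxylates that leaves aryl methyl ethers untouched.

**Step 4**
Reactants: 8 [6,7-dimethoxy-1-(4-methoxyphenyl)naphthalene-2,3-diyl]dimethanol
Product: 9 6,7-dimethoxy-1-(4-methoxyphenyl)naphthalene-2,3-dicarbaldehyde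
Conditions: (COCl)2 (4 equiv), DMSO (8 equiv), CH2Cl2, −78 °C; Et3N (12 equiv), −78 → 0 °C
Reagents that add atoms: none
Why: Swern oxidation activates both primary hydroxyl groups before base is added, so both reach the aldehyde level together and the lactol/lactone path typical of 1,2-bis(hydroxymethyl)arenes is avoided.

**Step 5**
Reactants: 10 (E)-4-methoxybut-3-en-2-one; 11 acetyl chloride
Product: 13 (E)-6-methoxyhex-5-ene-2,4-dione, via lithium dienolate 12 (not isolated)
Conditions: 10 (2 equiv), LiN(SiMe3)2 (2 equiv), THF, −78 °C; 11 (1 equiv), −78 °C; aq NH4Cl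
Reagents that add atoms: none
Why: Claisen-type C-acylation of a kinetic lithium enolate with an acid chloride, the established entry to 1-methoxy-1-ene-3,5-diones, in which the second equivalent of enolate takes up the acidic proton of 13 and the (E) geometry of 10 is carried over.

**Step 6**
Reactants: 9 6,7-dimethoxy-1-(4-methoxyphenyl)naphthalene-2,3-dicarbaldehyde; 13 (E)-6-methoxyhex-5-ene-2,4-dione
Product: 15 2,3-bis[(E)-1-hydroxy-7-methoxy-3,5-dioxohept-6-enyl]-6,7-dimethoxy-1-(4-methoxyphenyl)naphthalene (diastereomer mixture), via dilithium dianion 14 (not isolated)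
Conditions: 13 (2.6 equiv) added to LiN(i-Pr)2 (5.4 equiv), THF, −78 → −30 °C; 9, −78 → −30 °C; AcOH, −78 °C
Reagents that add atoms: none
Why: Aldol addition of a β-diketone dianion at its terminal, most basic carbon; the methyl group of 13 is the only remaining enolisable site because the other flank is a vinylogous ester, small aldehyde electrophiles suit the crowded C2/C3 positions, and the two new carbinol centres form without control and are erased in step 7.

**Step 7**
Reactants: 15 2,3-bis[(E)-1-hydroxy-7-methoxy-3,5-dioxohept-6-enyl]-6,7-dimethoxy-1-(4-methoxyphenyl)naphthalene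
Product: 16 2,3-bis[(E)-7-methoxy-1,3,5-trioxohept-6-enyl]-6,7-dimethoxy-1-(4-methoxyphenyl)naphthalene
Conditions: IBX (5 equiv), DMSO, 23 °C; crude product used directly
Reagents that add atoms: none
Why: IBX oxidation of β-hydroxy ketones to β-diketones under neutral conditions; the benzylic carbinols react readily, enol and aryl ethers are inert at 23 °C, and both carbinol stereocentres vanish.

**Step 8**
Reactants: 16 2,3-bis[(E)-7-methoxy-1,3,5-trioxohept-6-enyl]-6,7-dimethoxy-1-(4-methoxyphenyl)naphthalene
Product: 18 [6,7-dimethoxy-1-(4-methoxyphenyl)naphthalene-2,3-diyl]bis[(2,4-dihydroxyphenyl)methanone], via half-closed mono-resorcinol 17 (not isolated)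
Conditions: K2CO3 (8 equiv), dry MeOH (5 mM), Ar, 23 → 60 °C; then 1 M HCl, 0 °C
Reagents that add atoms: none
Why: Proposed new method: carbonate ionises each 1,3,5-triketone, and in the tautomer whose charge lies on C1′ (between the naphthyl ketone and C2′=O) the C4′ enone is free, so C1′ adds to the methoxy-bearing carbon C6′, methoxide leaves, and the resulting 4-acylcyclohex-5-ene-1,3-dione enolises to the 2,4-dihydroxyphenyl ketone, the less hindered C3 chain probably closing first (17). The closest known reaction types are the base-mediated aldol cyclisation of 3,5,7-tricarbonyl chains to acylresorcinols and the base-induced isomerisation of 2-(acylmethyl)pyran-4-ones to acylresorcinols; not yet shown are a β-methoxyvinyl ketone as acceptor and two such closures on neighbouring ring positions. Rings D and E each close 6-endo-trig at C6′ by forming the C1′–C6′ bond, and no stereocentre is created. The step needs C- over O-selectivity: attack by the C2′ enolate oxygen gives a pyran-4-one, but methoxide can reopen that ring at C6′, whereas the carbocycle aromatises to a phenoxide and cannot revert, so the mixture should drain towards 18. The enol ether keeps C5′ non-nucleophilic, which excludes the alternative fold (C5′ onto the naphthyl ketone), and ionisation of both chains together with high dilution should hold back the cross-chain aldol onto the neighbouring naphthyl carbonyl.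

**Step 9**
Reactants: 18 [6,7-dimethoxy-1-(4-methoxyphenyl)naphthalene-2,3-diyl]bis[(2,4-dihydroxyphenyl)methanone]
Product: 19 [6,7-dihydroxy-1-(4-hydroxyphenyl)naphthalene-2,3-diyl]bis[(2,4-dihydroxyphenyl)methanone] (CNP0304576.0)
Conditions: BBr3 (12 equiv), CH2Cl2, −78 → 23 °C; ice-water
Reagents that add atoms: none
Why: Lewis-acid cleavage of aryl methyl ethers with BBr3; the ketones and free phenols only bind the reagent (hence the excess) and are released on hydrolysis.

**Compound list**
1 | 3,4-dimethoxytoluene | Cc1ccc(OC)c(OC)c1 | starting material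
2 | 4-methoxybenzoyl chloride | COc1ccc(cc1)C(Cl)=O | starting material
3 | (4,5-dimethoxy-2-methylphenyl)(4-methoxyphenyl)methanone | COc1ccc(cc1)C(=O)c1cc(OC)c(OC)cc1C | intermediate
4 | dimethyl acetylenedicarboxylate | COC(=O)C#CC(=O)OC | starting material
5 | (E)-(3,4-dimethoxy-6-methylidenecyclohexa-2,4-dien-1-ylidene)(4-methoxyphenyl)methanol, photoenol with OH pointing away from the CH2 terminus | C=C1C=C(OC)C(OC)=C/C1=C(\O)c1ccc(OC)cc1 | intermediate
6 | dimethyl 1-hydroxy-6,7-dimethoxy-1-(4-methoxyphenyl)-1,4-dihydronaphthalene-2,3-dicarboxylate (racemic) | COC(=O)C1=C(C(=O)OC)C(O)(c2ccc(OC)cc2)c2cc(OC)c(OC)cc2C1 | intermediate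
7 | dimethyl 6,7-dimethoxy-1-(4-methoxyphenyl)naphthalene-2,3-dicarboxylate | COC(=O)c1cc2cc(OC)c(OC)cc2c(-c2ccc(OC)cc2)c1C(=O)OC | intermediate
8 | [6,7-dimethoxy-1-(4-methoxyphenyl)naphthalene-2,3-diyl]dimethanol | COc1ccc(cc1)-c1c(CO)c(CO)cc2cc(OC)c(OC)cc12 | intermediate
9 | 6,7-dimethoxy-1-(4-methoxyphenyl)naphthalene-2,3-dicarbaldehyde | COc1ccc(cc1)-c1c(C=O)c(C=O)cc2cc(OC)c(OC)cc12 | intermediate
10 | (E)-4-methoxybut-3-en-2-one | CO/C=C/C(C)=O | starting material
11 | acetyl chloride | CC(Cl)=O | starting material
12 | lithium (E)-4-methoxybuta-1,3-dien-2-olate | [Li+].C=C([O-])/C=C/OC | intermediate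
13 | (E)-6-methoxyhex-5-ene-2,4-dione | CC(=O)CC(=O)/C=C/OC | intermediate
14 | dilithium 1,3-dianion of (E)-6-methoxyhex-5-ene-2,4-dione | [Li+].[Li+].[CH2-]C(=O)[CH-]C(=O)/C=C/OC | intermediate
15 | 2,3-bis[(E)-1-hydroxy-7-methoxy-3,5-dioxohept-6-enyl]-6,7-dimethoxy-1-(4-methoxyphenyl)naphthalene (carbinol centres undefined, diastereomer mixture) | COc1ccc(cc1)-c1c(C(O)CC(=O)CC(=O)/C=C/OC)c(C(O)CC(=O)CC(=O)/C=C/OC)cc2cc(OC)c(OC)cc12 | intermediate
16 | 2,3-bis[(E)-7-methoxy-1,3,5-trioxohept-6-enyl]-6,7-dimethoxy-1-(4-methoxyphenyl)naphthalene | COc1ccc(cc1)-c1c(C(=O)CC(=O)CC(=O)/C=C/OC)c(C(=O)CC(=O)CC(=O)/C=C/OC)cc2cc(OC)c(OC)cc12 | intermediate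
17 | 3-(2,4-dihydroxybenzoyl)-2-[(E)-7-methoxy-1,3,5-trioxohept-6-enyl]-6,7-dimethoxy-1-(4-methoxyphenyl)naphthalene | COc1ccc(cc1)-c1c(C(=O)CC(=O)CC(=O)/C=C/OC)c(C(=O)c2ccc(O)cc2O)cc2cc(OC)c(OC)cc12 | intermediate
18 | [6,7-dimethoxy-1-(4-methoxyphenyl)naphthalene-2,3-diyl]bis[(2,4-dihydroxyphenyl)methanone] | COc1ccc(cc1)-c1c(C(=O)c2ccc(O)cc2O)c(C(=O)c2ccc(O)cc2O)cc2cc(OC)c(OC)cc12 | intermediate
19 | [6,7-dihydroxy-1-(4-hydroxyphenyl)naphthalene-2,3-diyl]bis[(2,4-dihydroxyphenyl)methanone] | O=C(c1ccc(O)cc1O)c1cc2cc(O)c(O)cc2c(-c2ccc(O)cc2)c1C(=O)c1ccc(O)cc1O | target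

**Step count**
Total: 9 steps. Longest linear sequence: 8 steps (steps 1–4 and 6–9, from 1). Step 5 is a one-step side branch.

**Steps most likely to fail**

**Step 8 (proposed new method).**
- Attack by the C2′ enolate oxygen at C6′ may outrun carbon attack, and reopening by methoxide may be too slow under carbonate.
- The enolate of one chain may add to the neighbouring naphthyl ketone in a five-membered cross-chain aldol closure.
- Methanolysis (retro-Claisen cleavage) may shorten the chains.

The fallback uses only known reaction types and attaches the rings ready-made. It sets out from dialdehyde 9. Commercial 2,4-dimethoxyphenylmagnesium bromide (THF, 0 °C) should add to both formyl groups to give the bis(diarylcarbinol) [6,7-dimethoxy-1-(4-methoxyphenyl)naphthalene-2,3-diyl]bis[(2,4-dimethoxyphenyl)methanol] F1. Dess–Martin periodinane should oxidise it to the heptamethyl ether [6,7-dimethoxy-1-(4-methoxyphenyl)naphthalene-2,3-diyl]bis[(2,4-dimethoxyphenyl)methanone] F2. BBr3, as in step 9 but in larger excess, should then cleave all seven methyl ethers, so the sequence comes back to the route at 19.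

**Step 6.**
- The dianion may self-condense by attack on the vinylogous ester of a second molecule.
- After the first addition the alkoxide may close onto the neighbouring formyl group as a lactolate and stall the second addition.

The fallback carries the six chain carbons in a stable cyclic form. It sets out from 13 and 9.
- Catalytic CF3CO2H in CH2Cl2 should close 13, with loss of methanol, to 2-methyl-4H-pyran-4-one F3.
- LiN(SiMe3)2 (THF, −78 °C) should remove a proton from the 2-methyl group to give lithium 2-methylidene-2H-pyran-4-olate F4.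
- F4 should add to both aldehydes of 9 to give the bis(pyranonyl carbinol) 2,3-bis[1-hydroxy-2-(4-oxo-4H-pyran-2-yl)ethyl]-6,7-dimethoxy-1-(4-methoxyphenyl)naphthalene F5.
- Dess–Martin oxidation should give the bis(pyranonylmethyl ketone) 2,3-bis[(4-oxo-4H-pyran-2-yl)acetyl]-6,7-dimethoxy-1-(4-methoxyphenyl)naphthalene F6.
- NaOMe in MeOH should add to C6 of each pyranone and open it. The sequence thereby comes back to the route at 16, formed as its enolate in the flask in which step 8 is run.

**Step 7.**
- The benzylic aldols may lose water or undergo retro-aldol cleavage.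
- The doubly activated methylene groups may be over-oxidised.
- The hindered C2 carbinol may lag behind.

The fallback avoids the carbinol oxidation level altogether. It sets out from diester 7. MeNH(OMe)·HCl with i-PrMgCl (THF, −20 → 23 °C) should give the bis(Weinreb amide) N2,N3,6,7-tetramethoxy-1-(4-methoxyphenyl)-N2,N3-dimethylnaphthalene-2,3-dicarboxamide F7. Dianion 14, made from 13 as in step 6, should add to both amides (Weinreb ketone synthesis). The chelated adducts persist until the acidic quench, so no triketone enolate is present to attack the neighbouring acyl group. The sequence comes back to the route at 16.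

**Further compounds**
F1 | step 8 | [6,7-dimethoxy-1-(4-methoxyphenyl)naphthalene-2,3-diyl]bis[(2,4-dimethoxyphenyl)methanol] (diastereomer mixture) | COc1ccc(cc1)-c1c(C(O)c2ccc(OC)cc2OC)c(C(O)c2ccc(OC)cc2OC)cc2cc(OC)c(OC)cc12
F2 | step 8 | [6,7-dimethoxy-1-(4-methoxyphenyl)naphthalene-2,3-diyl]bis[(2,4-dimethoxyphenyl)methanone] | COc1ccc(cc1)-c1c(C(=O)c2ccc(OC)cc2OC)c(C(=O)c2ccc(OC)cc2OC)cc2cc(OC)c(OC)cc12
F3 | step 6 | 2-methyl-4H-pyran-4-one | CC1=CC(=O)C=CO1
F4 | step 6 | lithium 2-methylidene-2H-pyran-4-olate | [Li+].C=C1C=C([O-])C=CO1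
F5 | step 6 | 2,3-bis[1-hydroxy-2-(4-oxo-4H-pyran-2-yl)ethyl]-6,7-dimethoxy-1-(4-methoxyphenyl)naphthalene (diastereomer mixture) | COc1ccc(cc1)-c1c(C(O)CC2=CC(=O)C=CO2)c(C(O)CC2=CC(=O)C=CO2)cc2cc(OC)c(OC)cc12
F6 | step 6 | 2,3-bis[(4-oxo-4H-pyran-2-yl)acetyl]-6,7-dimethoxy-1-(4-methoxyphenyl)naphthalene | COc1ccc(cc1)-c1c(C(=O)CC2=CC(=O)C=CO2)c(C(=O)CC2=CC(=O)C=CO2)cc2cc(OC)c(OC)cc12
F7 | step 7 | N2,N3,6,7-tetramethoxy-1-(4-methoxyphenyl)-N2,N3-dimethylnaphthalene-2,3-dicarboxamide | COc1ccc(cc1)-c1c(C(=O)N(C)OC)c(C(=O)N(C)OC)cc2cc(OC)c(OC)cc12
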